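**Retrosynthetic overview**
- The 7α-acetate comes from Mitsunobu inversion of the 7β-allylic alcohol; the C17 methylene comes from α-methylenation of a 7-ketone.
- Key step: one-carbon radical ring expansion (5→6) of a bicyclic siloxycyclopropane. It inserts C6 between C5 and the carbonyl carbon, so the oxygen ends at C7, and it sets the trans ring fusion at C5.
- Ring A is built on a cyclopentenone by conjugate addition/aldol annulation (sets quaternary C10); a conjugate methylation then gives the gem-dimethyl C4 and the regiodefined enol silane for the ring expansion.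
- C9 and the side chain come from a zinc/copper conjugate addition to (S)-4-silyloxycyclopentenone followed by elimination; C13 comes from CuH reduction of an unsaturated lactone.
- Ring order: five-membered ring (bought) → ring A → five-membered ring expanded to ring B.

Assumption: (S)-4-(tert-butyldimethylsilyloxy)cyclopent-2-enone and 2-(3-chloropropyl)-2-methyl-1,3-dioxolane are bought as such (catalogued protected forms of 4-hydroxycyclopent-2-enone and 5-chloropentan-2-one); ring positions are given in labdane numbering (C5, C7, C8, C9, C10 = naphthalene C4a, C3, C2, C1, C8a).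

**Step 1**
Reactants: 1 4-methyl-5,6-dihydro-2H-pyran-2-one
Product: 2 (4S)-4-methyloxan-2-one
Conditions: Cu(OAc)2·H2O (3 mol %), (S)-p-tol-BINAP (3 mol %; ligand antipode chosen to give the S lactone, checked by rotation), (EtO)2MeSiH, t-BuOH, toluene, 0 °C
Reagents that add atoms: none
Why: Buchwald-type CuH-catalysed asymmetric conjugate reduction, in which ligand-controlled hydride delivery to the β-carbon sets the future C13 stereocentre.

**Step 2**
Reactants: 2 (4S)-4-methyloxan-2-one
Product: 4 methyl (3R)-5-iodo-3-methylpentanoate, via silyl ester 3 (not isolated)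
Conditions: TMSI, CH2Cl2, rt; then MeOH, rt
Reagents that add atoms: iodotrimethylsilane (C[Si](C)(C)I); methanol (CO)
Why: Silyl iodide lactone opening (SN2 of iodide at the O–CH2 carbon of the O-silylated lactone) followed by methanolysis to the methyl ester leaves the stereocentre untouched (the descriptor becomes R only through CIP priorities).

**Step 3**
Reactants: 4 methyl (3R)-5-iodo-3-methylpentanoate; 5 (4S)-4-[(tert-butyldimethylsilyl)oxy]cyclopent-2-en-1-one
Product: 9 methyl (3S)-3-methyl-5-[(1S)-4-oxocyclopent-2-en-1-yl]pentanoate, via alkylzinc iodide 6 (not isolated), via silyl enol ether 7 (not isolated), via silyloxy ketone 8 (not isolated)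
Conditions: Zn, LiCl, THF, 40 °C; then 5, CuBr·SMe2 (10 mol %), TMSCl, DMPU, −20 °C; 1 M HCl; then DBU, CH2Cl2, 0 °C
Reagents that add atoms: none
Why: Knochel zinc insertion and Cu-catalysed conjugate addition (Nakamura–Kuwajima conditions) deliver the side chain anti to the silyloxy group, and E1cB loss of silanol then moves the enone, so the carbinol centre of 5 is relayed into C9.

**Step 4**
Reactants: 9 methyl (3S)-3-methyl-5-[(1S)-4-oxocyclopent-2-en-1-yl]pentanoate
Product: 11 methyl (3S)-3-methyl-5-[(1S)-2-methyl-4-oxocyclopent-2-en-1-yl]pentanoate, via magnesium enolate 10 (not isolated)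
Conditions: MeMgBr, CuBr·SMe2 (10 mol %), THF, −78 °C; then N-tert-butylbenzenesulfinimidoyl chloride, −78 °C → rt
Reagents that add atoms: methylmagnesium bromide (C[Mg]Br)
Why: Cu-catalysed conjugate methylation gives the enolate regiospecifically and Mukaiyama dehydrogenation re-forms the enone on the methyl-bearing carbon (C10), destroying the transient methyl stereocentre while C9 is untouched.

**Step 5**
Reactants: 11 methyl (3S)-3-methyl-5-[(1S)-2-methyl-4-oxocyclopent-2-en-1-yl]pentanoate; 12 2-(3-chloropropyl)-2-methyl-1,3-dioxolane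
Product: 16 methyl (3S)-5-[(1S,7aR)-4,7a-dimethyl-3-oxo-2,3,5,6,7,7a-hexahydro-1H-inden-1-yl]-3-methylpentanoate, via Grignard reagent 13 (not isolated), via silyl enol ether 14 (not isolated), via diketone 15 (not isolated)
Conditions: 12, Mg, THF; then 11, CuBr·SMe2 (10 mol %), TMSCl, DMPU, −78 → −40 °C; then HCl, MeOH, 60 °C
Reagents that add atoms: none
Why: Cu-catalysed conjugate addition anti to the C9 side chain sets quaternary C10 (methyl cis to the side chain), and acid unmasks the methyl ketone for an intramolecular aldol condensation (Robinson-type annulation) that closes ring A.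

**Step 6**
Reactants: 16 methyl (3S)-5-[(1S,7aR)-4,7a-dimethyl-3-oxo-2,3,5,6,7,7a-hexahydro-1H-inden-1-yl]-3-methylpentanoate
Product: 17 methyl (3S)-3-methyl-5-[(1S,7aR)-4,4,7a-trimethyl-3-[(trimethylsilyl)oxy]-2,4,5,6,7,7a-hexahydro-1H-inden-1-yl]pentanoate
Conditions: MeMgBr, CuBr·SMe2 (20 mol %), TMSCl, DMPU, THF, −78 → −30 °C; Et3N, cold NaHCO3 work-up
Reagents that add atoms: methylmagnesium bromide (C[Mg]Br); chlorotrimethylsilane (C[Si](C)(C)Cl)
Why: Cu-catalysed 1,4-addition of methyl to the s-cis alkylidene cyclopentanone (as with pulegone) creates the gem-dimethyl C4 and silyl trapping fixes the enol ether at C5=C7 regiospecifically, with no new stereocentre.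

**Step 7**
Reactants: 17 methyl (3S)-3-methyl-5-[(1S,7aR)-4,4,7a-trimethyl-3-[(trimethylsilyl)oxy]-2,4,5,6,7,7a-hexahydro-1H-inden-1-yl]pentanoate
Product: 18 siloxycyclopropane of 17 (CH2 bridging C5 and C7 on the face opposite the angular methyl)
Conditions: Et2Zn, CF3CO2H, CH2I2, CH2Cl2, 0 °C → rt
Reagents that add atoms: diiodomethane (ICI)
Why: Simmons–Smith cyclopropanation with the Shi carbenoid adds the future C6 to the electron-rich enol ether, expected from the less hindered α face, and either cyclopropane epimer converges in step 8.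

**Step 8**
Reactants: 18 siloxycyclopropane of 17
Product: 19 methyl (3S)-3-methyl-5-[(1S,4aS,8aR)-5,5,8a-trimethyl-3-oxodecahydronaphthalen-1-yl]pentanoate
Conditions: 9-mesityl-10-methylacridinium BF4 (5 mol %), 2,4,6-triisopropylbenzenethiol (20 mol %), MeOH (10 equiv), 1,2-dichloroethane, 450 nm LEDs, rt
Reagents that add atoms: none
Why: Proposed new method: the excited acridinium oxidises the siloxycyclopropane to its radical cation, methanol-assisted desilylation and β-scission of the internal C5–C7 bond give the ring-expanded tertiary C5 radical (C6 inserted, carbonyl now at C7), the hindered thiol transfers H to the α face anti to the axial C10 and 4β methyls to set the trans ring fusion, and back electron transfer to the thiyl radical closes a redox-neutral cycle; the closest known reaction types are the Fe(III)-mediated Ito–Saegusa ring expansion of bicyclic siloxycyclopropanes and acridinium/thiol radical-cation hydrofunctionalisation.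

**Step 9**
Reactants: 19 methyl (3S)-3-methyl-5-[(1S,4aS,8aR)-5,5,8a-trimethyl-3-oxodecahydronaphthalen-1-yl]pentanoate
Product: 23 methyl (3S)-3-methyl-5-[(1R,4aS,8aS)-5,5,8a-trimethyl-2-methylidene-3-oxodecahydronaphthalen-1-yl]pentanoate, via lithium enolate 20 (not isolated), via Mannich base 21 (not isolated), via ammonium iodide 22 (not isolated)
Conditions: LDA, THF, −78 °C; Me2N=CH2 I, −78 → 0 °C; then MeI, CH2Cl2, rt; then sat. NaHCO3, rt
Reagents that add atoms: N,N-dimethylmethyleneiminium iodide (C=[N+](C)C.[I-])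
Why: Kinetic enolisation goes toward C8 because the axial C6–H is shielded by the C10 and 4β methyls (as C2 over C4 in 3-keto-5α-steroids), and Mannich reaction with Eschenmoser's salt followed by quaternisation and elimination gives the exocyclic enone without a new stereocentre.

**Step 10**
Reactants: 23 methyl (3S)-3-methyl-5-[(1R,4aS,8aS)-5,5,8a-trimethyl-2-methylidene-3-oxodecahydronaphthalen-1-yl]pentanoate
Product: 24 methyl (3S)-5-[(1R,3S,4aS,8aS)-3-hydroxy-5,5,8a-trimethyl-2-methylidenedecahydronaphthalen-1-yl]-3-methylpentanoate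
Conditions: NaBH4, CeCl3·7H2O, MeOH, −40 °C
Reagents that add atoms: none
Why: Luche reduction is 1,2-selective and hydride enters along the unhindered axial (α) trajectory, giving the equatorial 7β-alcohol.

**Step 11**
Reactants: 24 methyl (3S)-5-[(1R,3S,4aS,8aS)-3-hydroxy-5,5,8a-trimethyl-2-methylidenedecahydronaphthalen-1-yl]-3-methylpentanoate
Product: 25 methyl (3S)-5-[(1R,3R,4aS,8aS)-3-(acetyloxy)-5,5,8a-trimethyl-2-methylidenedecahydronaphthalen-1-yl]-3-methylpentanoate
Conditions: AcOH, PPh3, DIAD, toluene, 0 °C → rt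
Reagents that add atoms: acetic acid (CC(=O)O)
Why: Mitsunobu reaction with acetic acid displaces the activated equatorial alcohol by SN2 with inversion, giving the axial 7α-acetate of the target.

**Compound list**
1 | 4-methyl-5,6-dihydro-2H-pyran-2-one | CC1=CC(=O)OCC1 | starting material
2 | (4S)-4-methyloxan-2-one | O=C1C[C@@H](C)CCO1 | intermediate
3 | trimethylsilyl (3R)-5-iodo-3-methylpentanoate | ICC[C@H](C)CC(=O)O[Si](C)(C)C | intermediate
4 | methyl (3R)-5-iodo-3-methylpentanoate | ICC[C@H](C)CC(=O)OC | intermediate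
5 | (4S)-4-[(tert-butyldimethylsilyl)oxy]cyclopent-2-en-1-one | O=C1C=C[C@@H](O[Si](C)(C)C(C)(C)C)C1 | starting material
6 | [(3R)-5-methoxy-3-methyl-5-oxopentyl]zinc iodide | I[Zn]CC[C@H](C)CC(=O)OC | intermediate
7 | methyl (3S)-5-[(1S,5S)-5-[(tert-butyldimethylsilyl)oxy]-3-[(trimethylsilyl)oxy]cyclopent-2-en-1-yl]-3-methylpentanoate | C[Si](C)(C)OC1=C[C@H](CC[C@H](C)CC(=O)OC)[C@@H](O[Si](C)(C)C(C)(C)C)C1 | intermediate
8 | methyl (3S)-5-[(1S,2S)-2-[(tert-butyldimethylsilyl)oxy]-4-oxocyclopentyl]-3-methylpentanoate (trans) | O=C1C[C@H](CC[C@H](C)CC(=O)OC)[C@@H](O[Si](C)(C)C(C)(C)C)C1 | intermediate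
9 | methyl (3S)-3-methyl-5-[(1S)-4-oxocyclopent-2-en-1-yl]pentanoate | O=C1C=C[C@@H](CC[C@H](C)CC(=O)OC)C1 | intermediate
10 | methyl (3S)-5-[(1S,2R)-4-[(bromomagnesio)oxy]-2-methylcyclopent-3-en-1-yl]-3-methylpentanoate (methyl trans to side chain) | Br[Mg]OC1=C[C@H](C)[C@@H](CC[C@H](C)CC(=O)OC)C1 | intermediate
11 | methyl (3S)-3-methyl-5-[(1S)-2-methyl-4-oxocyclopent-2-en-1-yl]pentanoate | O=C1C=C(C)[C@@H](CC[C@H](C)CC(=O)OC)C1 | intermediate
12 | 2-(3-chloropropyl)-2-methyl-1,3-dioxolane | CC1(CCCCl)OCCO1 | starting material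
13 | [3-(2-methyl-1,3-dioxolan-2-yl)propyl]magnesium chloride | CC1(CCC[Mg]Cl)OCCO1 | intermediate
14 | methyl (3S)-3-methyl-5-[(1S,2R)-2-methyl-2-[3-(2-methyl-1,3-dioxolan-2-yl)propyl]-4-[(trimethylsilyl)oxy]cyclopent-3-en-1-yl]pentanoate | C[Si](C)(C)OC1=C[C@](C)(CCCC2(C)OCCO2)[C@@H](CC[C@H](C)CC(=O)OC)C1 | intermediate
15 | methyl (3S)-3-methyl-5-[(1S,2S)-2-methyl-4-oxo-2-(4-oxopentyl)cyclopentyl]pentanoate | O=C1C[C@](C)(CCCC(C)=O)[C@@H](CC[C@H](C)CC(=O)OC)C1 | intermediate
16 | methyl (3S)-5-[(1S,7aR)-4,7a-dimethyl-3-oxo-2,3,5,6,7,7a-hexahydro-1H-inden-1-yl]-3-methylpentanoate | O=C1C[C@H](CC[C@H](C)CC(=O)OC)[C@@]2(C)CCCC(C)=C12 | intermediate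
17 | methyl (3S)-3-methyl-5-[(1S,7aR)-4,4,7a-trimethyl-3-[(trimethylsilyl)oxy]-2,4,5,6,7,7a-hexahydro-1H-inden-1-yl]pentanoate | C[Si](C)(C)OC1=C2C(C)(C)CCC[C@]2(C)[C@@H](CC[C@H](C)CC(=O)OC)C1 | intermediate
18 | siloxycyclopropane of 17: CH2 bridges indene C3 and C3a (1-siloxybicyclo[3.1.0]hexane unit), drawn with CH2 on the face opposite the 7a-methyl | C[Si](C)(C)O[C@]12C[C@H](CC[C@H](C)CC(=O)OC)[C@@]3(C)CCCC(C)(C)[C@@]31C2 | intermediate
19 | methyl (3S)-3-methyl-5-[(1S,4aS,8aR)-5,5,8a-trimethyl-3-oxodecahydronaphthalen-1-yl]pentanoate (trans-decalin, 7-ketone) | O=C1C[C@H]2C(C)(C)CCC[C@]2(C)[C@@H](CC[C@H](C)CC(=O)OC)C1 | intermediate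
20 | lithium enolate of 19 (O–Li on C7, C7=C8) | [Li]OC1=C[C@H](CC[C@H](C)CC(=O)OC)[C@@]2(C)CCCC(C)(C)[C@@H]2C1 | intermediate
21 | Mannich base: 19 carrying CH2NMe2 on C8 (drawn equatorial, 8α) | CN(C)C[C@@H]1C(=O)C[C@H]2C(C)(C)CCC[C@]2(C)[C@H]1CC[C@H](C)CC(=O)OC | intermediate
22 | trimethylammonium iodide of 21 | C[N+](C)(C)C[C@@H]1C(=O)C[C@H]2C(C)(C)CCC[C@]2(C)[C@H]1CC[C@H](C)CC(=O)OC.[I-] | intermediate
23 | methyl (3S)-3-methyl-5-[(1R,4aS,8aS)-5,5,8a-trimethyl-2-methylidene-3-oxodecahydronaphthalen-1-yl]pentanoate (7-oxo-8(17)-ene) | C=C1C(=O)C[C@H]2C(C)(C)CCC[C@]2(C)[C@H]1CC[C@H](C)CC(=O)OC | intermediate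
24 | methyl (3S)-5-[(1R,3S,4aS,8aS)-3-hydroxy-5,5,8a-trimethyl-2-methylidenedecahydronaphthalen-1-yl]-3-methylpentanoate (7β-ol) | C=C1[C@@H](O)C[C@H]2C(C)(C)CCC[C@]2(C)[C@H]1CC[C@H](C)CC(=O)OC | intermediate
25 | methyl (3S)-5-[(1R,3R,4aS,8aS)-3-(acetyloxy)-5,5,8a-trimethyl-2-methylidenedecahydronaphthalen-1-yl]-3-methylpentanoate | C=C1[C@H](OC(C)=O)C[C@H]2C(C)(C)CCC[C@]2(C)[C@H]1CC[C@H](C)CC(=O)OC | target

**Totals**
Total step count: 11. Longest linear sequence: 11 steps (1 → 25); 5 and 12 enter as bought materials.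

**Steps most likely to fail, with fallbacks**

Step 7 (cyclopropanation of a tetrasubstituted enol ether whose carbon C5 is flanked by two quaternary centres). The fallback sets out from 17 and comes back at 19, bypassing 18 and step 8, and brings in C6 as a C-bound one-carbon unit instead of a carbenoid. Mukaiyama hydroxymethylation of 17 (aq. HCHO, Yb(OTf)3 cat., THF) gives hydroxymethyl ketone F1. I2, PPh3 and imidazole convert it into iodomethyl ketone F2. Slow addition of Bu3SnH/AIBN (benzene, 80 °C) then triggers a Dowd–Beckwith ring expansion (3-exo attack of the primary radical on the carbonyl, β-scission) to the same C5 radical, which is reduced from the α face to 19.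

Step 8 (the proposed new photochemical ring expansion; possible failures are cleavage of the external cyclopropane bond, simple protodesilylation, or poor facial control of the H transfer). The fallback uses known chemistry, sets out from 18 and comes back at 19. FeCl3 in DMF at 0 °C (Ito–Saegusa ring expansion) gives chloro ketone F3. NaOAc in MeOH at reflux eliminates HCl to enone F4. Hydrogenation (H2, Pd/C, EtOAc) adds hydrogen to the α face of the C5=C6 bond, anti to the C10 methyl, to give trans-fused 19.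

Step 11 (Mitsunobu on an allylic alcohol next to an exocyclic methylene; SN2′ attack or elimination may compete). The fallback sets out from 23 and comes back at 25, setting C7 by reagent-controlled reduction and then acylating with retention. (S)-Me-CBS with catecholborane (toluene, −78 °C; alkenyl side as the large group) gives 7α-alcohol F5. Ac2O, DMAP and pyridine then give 25.

**Further compounds**
F1 | step 7 | methyl (3S)-5-[(1S,7aR)-3a-(hydroxymethyl)-4,4,7a-trimethyl-3-oxooctahydro-1H-inden-1-yl]-3-methylpentanoate (C3a configuration immaterial, drawn with CH2OH trans to the 7a-methyl) | O=C1C[C@H](CC[C@H](C)CC(=O)OC)[C@@]2(C)CCCC(C)(C)[C@@]21CO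
F2 | step 7 | methyl (3S)-5-[(1S,7aR)-3a-(iodomethyl)-4,4,7a-trimethyl-3-oxooctahydro-1H-inden-1-yl]-3-methylpentanoate | O=C1C[C@H](CC[C@H](C)CC(=O)OC)[C@@]2(C)CCCC(C)(C)[C@@]21CI
F3 | step 8 | 5-chloro derivative of 19 (Cl on ring-fusion carbon C5, drawn 5α; either epimer eliminates) | O=C1C[C@@]2(Cl)C(C)(C)CCC[C@]2(C)[C@@H](CC[C@H](C)CC(=O)OC)C1
F4 | step 8 | methyl (3S)-3-methyl-5-[(1S,8aR)-5,5,8a-trimethyl-3-oxo-1,2,3,5,6,7,8,8a-octahydronaphthalen-1-yl]pentanoate (C5=C6 enone) | O=C1C=C2C(C)(C)CCC[C@]2(C)[C@@H](CC[C@H](C)CC(=O)OC)C1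
F5 | step 11 | methyl (3S)-5-[(1R,3R,4aS,8aS)-3-hydroxy-5,5,8a-trimethyl-2-methylidenedecahydronaphthalen-1-yl]-3-methylpentanoate (7α-ol) | C=C1[C@H](O)C[C@H]2C(C)(C)CCC[C@]2(C)[C@H]1CC[C@H](C)CC(=O)OC
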